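Abbreviations: geranyl = (2E)-3,7-dimethylocta-2,6-dien-1-yl; prenyl = 3-methylbut-2-en-1-yl; Ar = 2-geranyl-3,4-dimethoxyphenyl. Flavanone numbering is used for the target, pyranone numbering for the ring-C intermediates.

**Plan**

- Feature: ring A is a pentasubstituted benzene (C5–OH, C6–prenyl, C7–OMe, C8–H, with C4a and C8a shared with pyranone ring C). A phenol carbon next to a C-substituent and then an alkoxy carbon is the pattern left when a ketene carbonyl (→ C5) and an ynol ether (→ C6, C7) are annulated onto a vinyl unit (→ C8, C8a, C4a).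
- Retrosynthesis: cut C5–C6, C7–C8 and C4a–C5 (C8–C8a arises by a 1,2-shift) to give diazoketone 20 and methoxyalkyne 18. Then cut the CO–CHN2 bond (acid 12), then O1–C2 and C2–C3 of ring C (aldehyde 6 + bis-silyl dienol ether 8), and last the aryl–geranyl and alkyne–prenyl bonds.
- Forward: ring B is geranylated, ring C is built on its aldehyde carbon, and ring A is closed last on the C5=C6 bond of the dihydropyranone.
- Stereochemistry: the only stereocentre, C2 (S), is set in step 3 by the Ti–(S)-BINOL catalyst and afterwards meets only near-neutral conditions. The E olefin of the geranyl chain comes with geranyl bromide.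

Key step: step 7

Assumption: with aldehyde 6 the Ti–BINOL catalyst is taken to show the facial sense usual for aromatic aldehydes, (S)-BINOL giving the (S)-carbinol carbon; if the sense proves opposite, (R)-BINOL is used in the same step.

**Route**

Step 1
Reactants: 1 veratraldehyde (3,4-dimethoxybenzaldehyde); 2 geranyl bromide
Product: 6 2-geranyl-3,4-dimethoxybenzaldehyde, via lithium α-amino alkoxide 3 (not isolated), via C2-lithiated amino alkoxide 4 (not isolated), via C2-geranylated amino alkoxide 5 (not isolated)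
Conditions: LiN(Me)CH2CH2NMe2 (from MeNHCH2CH2NMe2 and n-BuLi, 1.1 equiv), THF, −20 °C; n-BuLi (3 equiv), −20 °C; CuBr·SMe2 (10 mol %), 2 (4 equiv), −78 → 0 °C; H2O
Reagents that add atoms: none
Why: α-Amino alkoxide-directed ortho-lithiation, in which the in situ-masked aldehyde and the 3-methoxy group together direct n-BuLi to C2, followed by copper-catalysed SN2 allylation of the aryllithium with the primary allylic bromide (E olefin retained) and release of the aldehyde from the aminal alkoxide on aqueous work-up.

Step 2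
Reactants: 7 methyl 2,4-dioxopentanoate
Product: 8 methyl (2Z)-2,4-bis(trimethylsilyloxy)penta-2,4-dienoate
Conditions: TMSOTf (2.2 equiv), Et3N (2.5 equiv), Et2O, 0 °C → rt; pentane extraction, used without chromatography
Reagents that add atoms: trimethylsilyl trifluoromethanesulfonate, C[Si](C)(C)OS(=O)(=O)C(F)(F)F
Why: Double soft enolisation and O-silylation of a 1,3-dicarbonyl compound, the usual entry to 1,3-bis(silyloxy)dienes, should silylate the chelated C2 enol and then the C5 methyl group of the resulting vinylogous ester.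

Step 3
Reactants: 6 2-geranyl-3,4-dimethoxybenzaldehyde; 8 methyl (2Z)-2,4-bis(trimethylsilyloxy)penta-2,4-dienoate
Product: 10 methyl (2S)-2-(2-geranyl-3,4-dimethoxyphenyl)-4-oxo-3,4-dihydro-2H-pyran-6-carboxylate, via silylated aldol adduct 9 (not isolated)
Conditions: (S)-BINOL/Ti(Oi-Pr)4 (1:1, 20 mol %), 4 Å MS, THF, −78 → −20 °C; then TFA (5 mol %), CH2Cl2, −20 → 0 °C, pH 7 buffer quench
Reagents that add atoms: none
Why: Catalytic asymmetric Mukaiyama aldol addition of the terminal silyl enol ether of 8 to the titanium-bound aldehyde, followed by acid-catalysed cyclocondensation with loss of both silyl groups (a formal hetero-Diels–Alder reaction), should form ring C with C2 set as S by the BINOL–titanium complex shielding one aldehyde face, the acid being kept catalytic and brief to spare the electron-rich benzylic C2–O bond and the olefins.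

Step 4
Reactants: 10 methyl (2S)-2-(2-geranyl-3,4-dimethoxyphenyl)-4-oxo-3,4-dihydro-2H-pyran-6-carboxylate
Product: 12 (2S)-2-(2-geranyl-3,4-dimethoxyphenyl)-4-oxo-3,4-dihydro-2H-pyran-6-carboxylic acid, via trimethylstannyl ester 11 (not isolated)
Conditions: Me3SnOH (4 equiv), ClCH2CH2Cl, 70 °C; then cold 0.1 M aq HCl wash
Reagents that add atoms: trimethyltin hydroxide, C[Sn](C)(C)O
Why: Trimethyltin hydroxide ester cleavage is an essentially neutral hydrolysis, chosen because hydroxide could open the vinylogous ester or epimerise C2 by retro-oxa-Michael ring opening, whereas the tin reagent only exchanges the methyl ester for a stannyl ester that a cold dilute acid wash converts into the acid.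

Step 5
Reactants: 13 trichloroethylene; 14 prenyl bromide (1-bromo-3-methylbut-2-ene)
Product: 18 1-methoxy-5-methylhex-4-en-1-yne, via (E)-1,2-dichloro-1-methoxyethene 15 (not isolated), via chloro(methoxy)ethyne 16 (not isolated), via lithium methoxyacetylide 17 (not isolated)
Conditions: KH, MeOH (1.0 equiv), THF, 0 °C; 13, −50 °C → rt; n-BuLi (2.2 equiv), −78 → −40 °C; 14 (1.0 equiv), DMPU, −78 °C → rt; distillation
Reagents that add atoms: methanol, CO
Why: In the trichloroethylene route to alkynyl ethers, methoxide replaces one vinylic chloride, n-BuLi effects dehydrochlorination and then chlorine–lithium exchange, and the lithium alkoxyacetylide is C-alkylated (SN2) by the primary allylic bromide in the presence of DMPU, an amine-free sequence that should leave the skipped enyne unisomerised.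

Step 6
Reactants: 12 (2S)-2-(2-geranyl-3,4-dimethoxyphenyl)-4-oxo-3,4-dihydro-2H-pyran-6-carboxylic acid
Product: 20 (2S)-6-(diazoacetyl)-2-(2-geranyl-3,4-dimethoxyphenyl)-2,3-dihydro-4H-pyran-4-one, via acid chloride 19 (not isolated)
Conditions: Me2C=C(Cl)NMe2 (1.1 equiv), CH2Cl2, 0 °C; then CH2N2 (3 equiv), Et2O, −10 → 0 °C, dark; used at once
Reagents that add atoms: diazomethane, C=[N+]=[N-]
Why: Acylation of diazomethane by an acid chloride (first stage of the Arndt–Eistert sequence) should work because the chloroenamine makes the chloride without HCl (sparing the acid-labile olefins and C2), a second equivalent of diazomethane takes up the HCl, and the alkoxy-substituted trisubstituted C5=C6 bond is expected to be too poor a dipolarophile to intercept the reagent at low temperature.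

Step 7
Reactants: 20 (2S)-6-(diazoacetyl)-2-(2-geranyl-3,4-dimethoxyphenyl)-2,3-dihydro-4H-pyran-4-one; 18 1-methoxy-5-methylhex-4-en-1-yne
Product: 25 (2S)-2-(2-geranyl-3,4-dimethoxyphenyl)-5-hydroxy-7-methoxy-6-prenyl-2,3-dihydro-4H-chromen-4-one (CNP0112088.1), via vinylketene 21 (not isolated), via vinylcyclobutenone 22 (not isolated), via dienylketene 23 (not isolated), via cyclohexadienone 24 (not isolated)
Conditions: hν (blue LEDs, ca. 440 nm), 18 (2 equiv), degassed ClCH2CH2Cl, rt; then 80 °C, dark
Reagents that add atoms: none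
Why: Visible-light excitation of the diazoketone expels N2, and the Wolff 1,2-shift of pyranone C6 (future C8a) to the carbene carbon (future C8) gives vinylketene 21, whose carbonyl carbon (future C5) is attacked by the nucleophilic, prenyl-bearing carbon of ynol ether 18 in a regioselective [2+2] cycloaddition that forms C5–C6 and C7–C8 in cyclobutenone 22. Thermal 4π-electrocyclic opening of 22 gives dienylketene 23, which closes ring A as a six-membered carbocycle by 6π-electrocyclisation between the ketene carbon and pyranone C5 (future C4a), and dienone 24 enolises at once to the phenol because its C4a–H lies between two carbonyl groups. This is the Danheiser benzannulation in its photochemical Wolff variant, known for α,β-unsaturated α′-diazoketones with alkoxy- and siloxyalkynes. No stereocentre is created (cyclobutenone C4 and C4a of 24 are transient), and C2 is remote from every reacting atom and sees only neutral, base-free conditions and light that the flavanone chromophore should not absorb. The one selectivity needed is the [2+2] regiochemistry, secured by the polarity of the two partners (ynol ether β-carbon nucleophilic, ketene carbonyl carbon electrophilic), which alone fixes the 5-OH/6-prenyl/7-OMe/8-H order, while the ring-enforced geometry of the C5=C6 bond holds the C4 carbonyl trans to the ketene so that oxa-6π closure to a 2-pyranone cannot compete. The chelated 5-OH of the product is a poor nucleophile and should not be acylated by remaining ketene, and a methyl ynol ether cannot fragment by retro-ene loss of an alkene at 80 °C.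

**Compound list**

1 | veratraldehyde (3,4-dimethoxybenzaldehyde) | COc1ccc(C=O)cc1OC | starting material
2 | geranyl bromide [(2E)-1-bromo-3,7-dimethylocta-2,6-diene] | BrC/C=C(\C)CCC=C(C)C | starting material
3 | lithium (3,4-dimethoxyphenyl){[2-(dimethylamino)ethyl](methyl)amino}methanolate (α-amino alkoxide of 1, racemic at the aminal carbon; not isolated) | [Li]OC(N(C)CCN(C)C)c1ccc(OC)c(OC)c1 | intermediate
4 | C2-lithio derivative of 3 (lithium between the aminal carbon and the 3-OMe group; not isolated) | [Li]OC(N(C)CCN(C)C)c1ccc(OC)c(OC)c1[Li] | intermediate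
5 | C2-geranylated α-amino alkoxide (not isolated) | [Li]OC(N(C)CCN(C)C)c1ccc(OC)c(OC)c1C/C=C(\C)CCC=C(C)C | intermediate
6 | 2-[(2E)-3,7-dimethylocta-2,6-dien-1-yl]-3,4-dimethoxybenzaldehyde | O=Cc1ccc(OC)c(OC)c1C/C=C(\C)CCC=C(C)C | intermediate
7 | methyl 2,4-dioxopentanoate | COC(=O)C(=O)CC(C)=O | starting material
8 | methyl (2Z)-2,4-bis(trimethylsilyloxy)penta-2,4-dienoate | COC(=O)/C(O[Si](C)(C)C)=C/C(=C)O[Si](C)(C)C | intermediate
9 | methyl (2Z,6S)-6-Ar-4-oxo-2,6-bis(trimethylsilyloxy)hex-2-enoate (not isolated) | COC(=O)/C(O[Si](C)(C)C)=C/C(=O)C[C@@H](c1ccc(OC)c(OC)c1C/C=C(\C)CCC=C(C)C)O[Si](C)(C)C | intermediate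
10 | methyl (2S)-2-Ar-4-oxo-3,4-dihydro-2H-pyran-6-carboxylate | COC(=O)C1=CC(=O)C[C@@H](c2ccc(OC)c(OC)c2C/C=C(\C)CCC=C(C)C)O1 | intermediate
11 | trimethylstannyl (2S)-2-Ar-4-oxo-3,4-dihydro-2H-pyran-6-carboxylate (not isolated) | C[Sn](C)(C)OC(=O)C1=CC(=O)C[C@@H](c2ccc(OC)c(OC)c2C/C=C(\C)CCC=C(C)C)O1 | intermediate
12 | (2S)-2-Ar-4-oxo-3,4-dihydro-2H-pyran-6-carboxylic acid | OC(=O)C1=CC(=O)C[C@@H](c2ccc(OC)c(OC)c2C/C=C(\C)CCC=C(C)C)O1 | intermediate
13 | trichloroethylene | ClC=C(Cl)Cl | starting material
14 | prenyl bromide (1-bromo-3-methylbut-2-ene) | CC(C)=CCBr | starting material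
15 | (E)-1,2-dichloro-1-methoxyethene (not isolated) | CO/C(Cl)=C\Cl | intermediate
16 | chloro(methoxy)ethyne (not isolated) | COC#CCl | intermediate
17 | lithium methoxyacetylide (not isolated) | COC#C[Li] | intermediate
18 | 1-methoxy-5-methylhex-4-en-1-yne | COC#CCC=C(C)C | intermediate
19 | (2S)-2-Ar-4-oxo-3,4-dihydro-2H-pyran-6-carbonyl chloride (not isolated) | ClC(=O)C1=CC(=O)C[C@@H](c2ccc(OC)c(OC)c2C/C=C(\C)CCC=C(C)C)O1 | intermediate
20 | (2S)-6-(diazoacetyl)-2-Ar-2,3-dihydro-4H-pyran-4-one | [N-]=[N+]=CC(=O)C1=CC(=O)C[C@@H](c2ccc(OC)c(OC)c2C/C=C(\C)CCC=C(C)C)O1 | intermediate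
21 | (2S)-2-Ar-6-(2-oxoethenyl)-2,3-dihydro-4H-pyran-4-one (vinylketene; not isolated) | O=C=CC1=CC(=O)C[C@@H](c2ccc(OC)c(OC)c2C/C=C(\C)CCC=C(C)C)O1 | intermediate
22 | 3-methoxy-2-prenyl-4-[(2S)-2-Ar-4-oxo-3,4-dihydro-2H-pyran-6-yl]cyclobut-2-en-1-one (both epimers at cyclobutenone C4; not isolated) | COC1=C(CC=C(C)C)C(=O)C1C1=CC(=O)C[C@@H](c2ccc(OC)c(OC)c2C/C=C(\C)CCC=C(C)C)O1 | intermediate
23 | (2S)-2-Ar-6-[(1E)-2-methoxy-6-methyl-3-(oxomethylidene)hepta-1,5-dien-1-yl]-2,3-dihydro-4H-pyran-4-one (dienylketene; not isolated) | O=C=C(CC=C(C)C)/C(OC)=C\C1=CC(=O)C[C@@H](c2ccc(OC)c(OC)c2C/C=C(\C)CCC=C(C)C)O1 | intermediate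
24 | (2S)-2-Ar-7-methoxy-6-prenyl-2,3-dihydro-4H-chromene-4,5(4aH)-dione (keto tautomer of 25, both epimers at C4a; not isolated) | COC1=C(CC=C(C)C)C(=O)C2C(=O)C[C@@H](c3ccc(OC)c(OC)c3C/C=C(\C)CCC=C(C)C)OC2=C1 | intermediate
25 | (2S)-2-{2-[(2E)-3,7-dimethylocta-2,6-dien-1-yl]-3,4-dimethoxyphenyl}-5-hydroxy-7-methoxy-6-(3-methylbut-2-en-1-yl)-2,3-dihydro-4H-chromen-4-one | COc1cc2c(c(O)c1CC=C(C)C)C(=O)C[C@@H](c1ccc(OC)c(OC)c1C/C=C(\C)CCC=C(C)C)O2 | target

**Step count and risks**

Total step count: 7. Longest linear sequence: 5 (steps 1, 3, 4, 6, 7; the same length from 7 through steps 2, 3, 4, 6, 7). The alkyne branch is step 5.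

Steps most likely to fail:

1. Step 7. Capture of the short-lived vinylketene by the alkynyl ether may lose out to ketene oligomerisation. Dipolar addition of the diazo group to the electron-rich alkyne before photolysis, or a sluggish Wolff shift from the push–pull diazoketone, are further risks. The volatile, acid-sensitive methyl ynol ether may also be lost. The fallback exchanges the ketenophile for a silyl ynol ether, the sturdiest partner for this annulation, and moves the O-methylation to the end. It sets out from diazoketone 20 and prenyl bromide 14 and returns at 25. Copper(I)-catalysed coupling of 14 with ethynylmagnesium bromide should give 5-methylhex-4-en-1-yne F1. Its lithium acetylide (LiHMDS) is oxidised with lithium tert-butyl peroxide to the ynolate, which TIPSOTf silylates on oxygen to give triisopropyl[(5-methylhex-4-en-1-yn-1-yl)oxy]silane F2. Irradiation of 20 with F2 under the conditions of step 7 should give (2S)-2-Ar-5-hydroxy-6-prenyl-7-(triisopropylsilyloxy)chroman-4-one F3. TBAF buffered with acetic acid should free the 7-phenol, (2S)-2-Ar-5,7-dihydroxy-6-prenylchroman-4-one F4. Ethereal diazomethane should then methylate only the more acidic, non-chelated 7-OH, giving 25.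

2. Step 6. 1,3-Dipolar cycloaddition of diazomethane to the acceptor-flanked C5=C6 bond (pyrazoline formation) may compete with C-acylation, and adventitious HCl may ionise the benzylic C2–O bond. The fallback builds the diazo group without any free diazoalkane. It sets out from acid chloride 19 and returns at 20. (N-Isocyanoimino)triphenylphosphorane adds through its isocyanide carbon to the acid chloride (Nef isocyanide reaction) in CH2Cl2 to give the α-keto hydrazonoyl chloride, 2-[(2S)-2-Ar-4-oxo-3,4-dihydro-2H-pyran-6-yl]-2-oxo-N-(triphenylphosphoranylideneamino)ethanimidoyl chloride F5. Water with NaHCO3 should then cleave the P=N bond and, with loss of HCl, leave the diazo group on the new carbon, giving 20.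

3. Step 3. The ester-bearing diene is a weaker nucleophile than simple bis(silyloxy)dienes and the aldehyde is electron-rich and ortho-substituted, so slow turnover, an uncatalysed silyl-transfer background and poor facial discrimination may erode the enantiomeric purity. The fallback replaces catalyst control by a stoichiometric chiral reagent and builds ring C stepwise. It sets out from aldehyde 6 and returns at 10. Brown allylation with (−)-B-allyldiisopinocampheylborane (Et2O, −78 °C, ethanolamine work-up) should give (1S)-1-Ar-but-3-en-1-ol F6. Silylation (TBSCl, imidazole) gives the TBS ether F7. Tsuji–Wacker oxidation (PdCl2 cat., CuCl, O2, DMF/H2O), which touches only the monosubstituted olefin, gives (4S)-4-Ar-4-(tert-butyldimethylsilyloxy)butan-2-one F8. Claisen condensation of its kinetic methyl enolate (LiHMDS, −78 °C) with dimethyl oxalate gives methyl (6S)-6-Ar-6-(tert-butyldimethylsilyloxy)-2,4-dioxohexanoate F9. Buffered HF·pyridine in THF followed by catalytic PPTS should remove the silyl group and cyclodehydrate the hydroxy diketo ester to 10.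

**Further compounds**

F1 | step 7 | 5-methylhex-4-en-1-yne | C#CCC=C(C)C
F2 | step 7 | triisopropyl[(5-methylhex-4-en-1-yn-1-yl)oxy]silane | CC(C)[Si](OC#CCC=C(C)C)(C(C)C)C(C)C
F3 | step 7 | (2S)-2-(2-geranyl-3,4-dimethoxyphenyl)-5-hydroxy-6-prenyl-7-(triisopropylsilyloxy)chroman-4-one | CC(C)[Si](Oc1cc2c(c(O)c1CC=C(C)C)C(=O)C[C@@H](c1ccc(OC)c(OC)c1C/C=C(\C)CCC=C(C)C)O2)(C(C)C)C(C)C
F4 | step 7 | (2S)-2-(2-geranyl-3,4-dimethoxyphenyl)-5,7-dihydroxy-6-prenylchroman-4-one | Oc1cc2c(c(O)c1CC=C(C)C)C(=O)C[C@@H](c1ccc(OC)c(OC)c1C/C=C(\C)CCC=C(C)C)O2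
F5 | step 6 | 2-[(2S)-2-(2-geranyl-3,4-dimethoxyphenyl)-4-oxo-3,4-dihydro-2H-pyran-6-yl]-2-oxo-N-(triphenylphosphoranylideneamino)ethanimidoyl chloride | ClC(=NN=P(c1ccccc1)(c1ccccc1)c1ccccc1)C(=O)C1=CC(=O)C[C@@H](c2ccc(OC)c(OC)c2C/C=C(\C)CCC=C(C)C)O1
F6 | step 3 | (1S)-1-(2-geranyl-3,4-dimethoxyphenyl)but-3-en-1-ol | C=CC[C@@H](c1ccc(OC)c(OC)c1C/C=C(\C)CCC=C(C)C)O
F7 | step 3 | tert-butyl{[(1S)-1-(2-geranyl-3,4-dimethoxyphenyl)but-3-en-1-yl]oxy}dimethylsilane | C=CC[C@@H](c1ccc(OC)c(OC)c1C/C=C(\C)CCC=C(C)C)O[Si](C)(C)C(C)(C)C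
F8 | step 3 | (4S)-4-(tert-butyldimethylsilyloxy)-4-(2-geranyl-3,4-dimethoxyphenyl)butan-2-one | CC(=O)C[C@@H](c1ccc(OC)c(OC)c1C/C=C(\C)CCC=C(C)C)O[Si](C)(C)C(C)(C)C
F9 | step 3 | methyl (6S)-6-(tert-butyldimethylsilyloxy)-6-(2-geranyl-3,4-dimethoxyphenyl)-2,4-dioxohexanoate | COC(=O)C(=O)CC(=O)C[C@@H](c1ccc(OC)c(OC)c1C/C=C(\C)CCC=C(C)C)O[Si](C)(C)C(C)(C)C
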